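Do I need more catalyst or more time for a flask with twice the solid substrate of the cedar run, or can I leave both as they are?

- cedar: solid substrate 0.40 M; free catalyst 2.6 mol%; run made earlier
- flask: solid substrate 0.80 M; free catalyst 2.6 mol%; time 25 min

- cedar (time / min: product / %, starting material / %): 0.417: 2.6, 18.5; 0.833: 6.6, 30.9; 1.33: 13.5, 38.0; 2.50: 35.7, 41.9; 5.00: 75.4, 26.6

(each reading ± 1 percentage point)

- at the start none of the solid substrate is in solution
- what has only dissolved of solid substrate counts as not reacted
- starting material means what is dissolved; the solid is not counted in it
- no earlier run changes the charge of free catalyst; that part of a forecast is a guess
- a reading or a percentage of product counts all its forms, free or not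
- the reaction counts as stopped when no species that holds the solid substrate changes by six tenths of a point or more over the second half of the time

1. which holds at 25 min: what has brought the reaction to rest, or that it has not come to rest (for what has run out or reacted, a solid counts together with what of it has only dissolved) (all of the solid substrate has reacted / it is still moving / no working catalyst is left / forward and back rates have come level)
2. product at 25 min, in percent of the solid substrate charged
3. starting material at 25 min, in percent of the solid substrate charged

I decide by a balance of the catalyst, the reagent charged in the smaller amount. To turn the whole charge into product, each catalyst must make 38.5 turns, the turnover number this recipe demands. The loading is the same in both flasks, so the demand is the same. The cedar run reads 29.0 turns at 5.00 min, and its pace between its last readings reads 6.11 min⁻¹ in turns per catalyst. If the new flask keeps that pace of the cedar run from the same count on, my estimate closes the count at about 6.55 min, well before 25 min. I expect the pace to fall as starting material thins, and no earlier run changes the catalyst charge, so this is partly a guess. Even so, I leave the loading at 2.6 mol% and the time at 25 min.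

The forecast says that at the asked time this holds: all of the solid substrate has reacted. It gives product 99 % and starting material 0.5 %, and keeps a margin: “A hidden equilibrium or late catalyst loss can't be excluded”.

In the flask this holds: forward and back rates have come level. It gives product 96.8 % and starting material 2.75 %.

    starting material + free catalyst ⇌ catalyst intermediate (K = 1.10 M⁻¹, k = 2.70 M⁻¹ s⁻¹)
    catalyst intermediate ⇌ free catalyst + product (K = 0.660 M, k = 1.30 s⁻¹)
    2 catalyst intermediate → spent catalyst (k = 0.910 M⁻¹ s⁻¹)
    solid substrate ⇌ starting material, rate k4*(cs4 - [starting material]) while solid is left; crystals form when [starting material] > cs4 (solubility = 0.260 M, k = 0.0160 s⁻¹)
    crystals ⇌ product, rate k5*(cs5 - [product]) while solid is left; crystals form when [product] > cs5 (solubility = 16.0 mM, k = 0.410 s⁻¹)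

My count and the forecast's ending part from the flask at the last turns. This flask has come to rest: over the second half of the time, no share of a substrate, an intermediate or a product moves by more than 0.057 percentage points. It has made 37.2 of the 38.5 turns; 1.06 turns stand unpaid as starting material and 0.168 in catalyst intermediate and spent catalyst, with 83.2 % of the catalyst free. The neighbour flask, charged at 0.20 M, has more unpaid as starting material at the same time, 4.29 turns, with more catalyst free, 94.6 %. Left until 250 min, this flask falls to 66.9 % free catalyst, still holds 1.06 turns as starting material, and loses 0.42 points of product.

The readings are calculated on assumed constants, noise included.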